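**Retrosynthetic overview**

1. The target is a trans-(2S,3S)-2,3-diaryl-2,3-dihydrobenzofuran whose C4 is bonded to C3 of a (2R,3R,4S,5R)-tetraaryloxolane (aryl groups on oxolane C2, C3 and C4 mutually cis, C5 aryl trans). All eight phenols are carried as benzyl-type ethers and freed last by hydrogenolysis, because acid would epimerise the cis benzylic ether carbons.
2. Feature the plan rests on: the 3,5-dihydroxyphenyl ring on C3 of the dihydrobenzofuran ring (O1, C2, C3, C3a, C7a) is a resorcinol, so it is grown on C3 and not coupled to it. Its ipso carbon is a ketone carbon already bonded to C3; the other five ring carbons are a dioxinone-masked β-polycarbonyl chain, folded by aldol condensation and then decarboxylated.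
3. Disconnections: oxolane C2–H and C3–H by syn hydrogenation of a 2,3-diaryl-4,5-dihydrofuran; oxolane C3–benzofuran C4 by Negishi coupling at the C4 bromide; resorcinol ring by ketene formation, methanol capture and aldol aromatisation; chain by Claisen acylation of a keto-dioxinone dianion; dihydrofuran by dirhodium-carbenoid C–H insertion.
4. Ring order: benzofuran benzene ring (bought), dihydrofuran ring (step 8), resorcinol ring on C3 (step 12), butenolide and dihydrofuran of the oxolane fragment (steps 16 and 18), oxolane stereocentres C2 and C3 (step 21).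

Key step: step 12

Assumption: the enantiomer of Rh2(PTTL)4, dirhodium tetrakis[N-phthaloyl-tert-leucinate], is taken to be the one that gives the (2S,3R) cis ester in step 8. (R,R)-ProPhenol is taken to give the S alcohol in step 15; if its sense is the opposite, the mirror-image ligand is used and nothing else changes.

Abbreviations in names: Q = (2S,3S)-2-[4-(benzyloxy)phenyl]-6-{[4-(benzyloxy)benzyl]oxy}-4-bromo-2,3-dihydro-1-benzofuran-3-yl; Ar = 2-bromo-4,6-bis{[4-(benzyloxy)benzyl]oxy}phenyl.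

**Route**

Step 1
Reactants: 1 1-bromo-3,5-dimethoxybenzene
Product: 3 2-bromo-4,6-dimethoxybenzaldehyde, via aryl iminium chloride 2 (not isolated)
Conditions: POCl3, DMF, 0 to 90 °C; then H2O, 50 °C
Reagents that add atoms: N,N-dimethylformamide CN(C)C=O; water O
Why: Vilsmeier–Haack formylation, in which the chloroiminium ion attacks the ring carbon para to one methoxy group and ortho to the other (next to bromine) rather than the carbon between the two methoxy groups, and water hydrolyses iminium salt 2.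

Step 2
Reactants: 3 2-bromo-4,6-dimethoxybenzaldehyde
Product: 4 2-bromo-4,6-dihydroxybenzaldehyde
Conditions: BBr3 (3 equiv), CH2Cl2, −78 °C to rt; then H2O
Reagents that add atoms: none
Why: Lewis-acid cleavage of both aryl methyl ethers by BBr3 frees the phenols, so that the methyl groups needed for step 1 can be replaced by groups that hydrogenolysis removes at the end.

Step 3
Reactants: 4 2-bromo-4,6-dihydroxybenzaldehyde; 5 4-(benzyloxy)benzyl chloride (two equivalents)
Product: 6 2-bromo-4,6-bis{[4-(benzyloxy)benzyl]oxy}benzaldehyde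
Conditions: 5 (2.2 equiv in all), K2CO3 (3 equiv), KI (cat.), DMF, 60 °C
Reagents that add atoms: 4-(benzyloxy)benzyl chloride ClCc1ccc(OCc2ccccc2)cc1
Why: Twofold Williamson ether synthesis that consumes two molecules of chloride 5 (the second is the atom-adding reagent listed above), one on each phenoxide, in which the ether ortho to the aldehyde supplies the benzylic CH2 that becomes C2 with its 4-(benzyloxy)phenyl group and the para ether protects the future C6 oxygen.

Step 4
Reactants: 6 2-bromo-4,6-bis{[4-(benzyloxy)benzyl]oxy}benzaldehyde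
Product: 8 2-Ar-acetonitrile, via N-(1-tosylalkenyl)formamide 7 (not isolated)
Conditions: TosMIC, KOt-Bu, DME, −40 °C; then MeOH, reflux
Reagents that add atoms: p-toluenesulfonylmethyl isocyanide Cc1ccc(cc1)S(=O)(=O)C[N+]#[C-]
Why: Van Leusen reductive cyanation, in which the TosMIC anion adds to the aldehyde, the oxazoline opens to formamide 7, and methanolysis with loss of sulfinate gives the one-carbon-longer nitrile under basic conditions that spare the acid-labile 4-alkoxybenzyl ethers.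

Step 5
Reactants: 8 2-Ar-acetonitrile
Product: 9 2-Ar-acetic acid
Conditions: KOH, EtOH–H2O, reflux; then cold 1 M HCl
Reagents that add atoms: potassium hydroxide [K+].[OH-]; water O
Why: Alkaline nitrile hydrolysis through the primary amide, which benzyl ethers and the aryl bromide tolerate, followed by a brief cold acidification that does not cleave the ethers.

Step 6
Reactants: 9 2-Ar-acetic acid
Product: 10 methyl 2-Ar-acetate
Conditions: MeI, K2CO3, DMF, rt
Reagents that add atoms: iodomethane CI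
Why: SN2 O-alkylation of the carboxylate by iodomethane gives the methyl ester without acid.

Step 7
Reactants: 10 methyl 2-Ar-acetate
Product: 11 methyl 2-Ar-2-diazoacetate
Conditions: p-ABSA, DBU, MeCN, 0 °C to rt
Reagents that add atoms: 4-acetamidobenzenesulfonyl azide CC(=O)Nc1ccc(cc1)S(=O)(=O)N=[N+]=[N-]
Why: Regitz diazo transfer, in which the ester enolate attacks the sulfonyl azide and loss of the sulfonamide leaves the aryldiazoacetate.

Step 8
Reactants: 11 methyl 2-Ar-2-diazoacetate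
Product: 12 methyl (2S,3R)-2-[4-(benzyloxy)phenyl]-6-{[4-(benzyloxy)benzyl]oxy}-4-bromo-2,3-dihydro-1-benzofuran-3-carboxylate (cis)
Conditions: Rh2(PTTL)4 (1 mol %, the enantiomer that leads to the 2S series), toluene, −60 °C
Reagents that add atoms: none
Why: Intramolecular 1,5 C–H insertion of the dirhodium carbenoid into the benzylic C–H bond of the ortho ether closes the dihydrofuran ring, the concerted insertion giving the cis ester and the chiral carboxylate ligands choosing the enantiotopic hydrogen, which sets C2 as S (and C3 as R).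

Step 9
Reactants: 12 cis ester
Product: 14 Q-carboxylic acid (trans; 2S,3S), via trans methyl ester 13 (not isolated)
Conditions: NaOMe (0.3 equiv), MeOH–THF, rt; then LiOH, H2O, 40 °C; then cold 1 M HCl
Reagents that add atoms: lithium hydroxide [Li+].[OH-]
Why: Base-mediated epimerisation through the ester enolate moves C3 to the more stable trans arrangement (C3 becomes S, C2 is untouched), and addition–elimination saponification by hydroxide then gives the acid.

Step 10
Reactants: 15 2,2,6-trimethyl-4H-1,3-dioxin-4-one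
Product: 17 2,2-dimethyl-6-(2-oxopropyl)-4H-1,3-dioxin-4-one, via lithium dienolate 16 (not isolated)
Conditions: LiN(SiMe3)2 (2 equiv), THF, −78 °C; AcCl (1 equiv); aq. NH4Cl
Reagents that add atoms: acetyl chloride CC(Cl)=O
Why: Vinylogous Claisen acylation of the dioxinone dienolate at its terminal carbon, the second equivalent of base deprotonating the more acidic product so that it is not acylated again.

Step 11
Reactants: 14 Q-carboxylic acid; 17 2,2-dimethyl-6-(2-oxopropyl)-4H-1,3-dioxin-4-one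
Product: 20 6-(4-Q-2,4-dioxobutyl)-2,2-dimethyl-4H-1,3-dioxin-4-one, via acyl imidazolide 18 (not isolated), via dianion 19 (not isolated)
Conditions: 14, CDI, THF, rt; 17, LiN(iPr)2 (2.1 equiv), THF, −78 °C; combine at −78 °C (19 in excess); AcOH
Reagents that add atoms: none
Why: Crossed Claisen condensation, in which the terminal carbon of dianion 19 attacks acyl imidazolide 18 at −78 °C faster than it removes the C3 proton, and the β-diketone formed is deprotonated at once, which shields C3 from enolisation.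

Step 12
Reactants: 20 6-(4-Q-2,4-dioxobutyl)-2,2-dimethyl-4H-1,3-dioxin-4-one
Product: 23 methyl 2-Q-4,6-dihydroxybenzoate, via acylketene 21 (not isolated), via triketo ester 22 (not isolated)
Conditions: MeOH (20 equiv), PhMe, 110 °C, sealed tube; then Cs2CO3 (2 equiv), MeOH, 0 °C to rt; then AcOH
Reagents that add atoms: methanol CO
Why: Heating opens the dioxinone by retro-[4+2] loss of acetone to acylketene 21, which the excess of methanol should capture faster than the chain enol can (that path would give a 4-hydroxypyran-2-one), so that linear 3,5,7-trioxo ester 22 results. With Cs2CO3 in methanol the ester α-carbon (chain C2, as its enolate) adds to the C7 ketone bonded to benzofuran C3, and two dehydrations with enolisation give the arene, forming one ring C–C bond and a six-membered aromatic ring made of the ketone carbon and five chain carbons. The closest known reaction is the biomimetic aldol aromatisation of dioxinone-derived triketo esters to β-resorcylates, the orsellinate fold of polyketide biosynthesis. The ring closes in the 6-(enolendo)-exo-trig mode, whereas the competing Claisen closure (C6 onto the ester carbonyl, to an acylphloroglucinol) needs a chelating counter-ion in aprotic medium and is disfavoured by the protic solvent and the caesium ion. No stereocentre is formed, and C2 and C3 are kept because the C7 carbonyl sits in an enolised β-diketone, then in an aldolate and finally in an arene, so that C3–H is never the acidic site and the aryloxy group on C2 is not expelled; the trans arrangement is in any case the stable one. The step therefore needs aldol over Claisen regioselectivity and intermolecular over intramolecular ketene capture, secured by the methanol excess and the mild carbonate base.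

Step 13
Reactants: 23 methyl 2-Q-4,6-dihydroxybenzoate
Product: 25 5-Q-benzene-1,3-diol, via resorcylic acid 24 (not isolated)
Conditions: KOH, MeOH–H2O, 90 °C, sealed, argon; then AcOH to pH 6
Reagents that add atoms: none
Why: Hydroxide cleaves the hindered ester and the 2,4-dihydroxybenzoate then loses CO2 by ipso protonation of the electron-rich ring, the known protodecarboxylation of β-resorcylic acids.

Step 14
Reactants: 25 5-Q-benzene-1,3-diol
Product: 26 (2S,3S)-2-[4-(benzyloxy)phenyl]-6-{[4-(benzyloxy)benzyl]oxy}-3-[3,5-bis(benzyloxy)phenyl]-4-bromo-2,3-dihydro-1-benzofuran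
Conditions: BnBr, K2CO3, DMF, rt
Reagents that add atoms: benzyl bromide BrCc1ccccc1
Why: Williamson benzylation of the two phenols gives ethers that survive the organometallic coupling and fall to hydrogenolysis.

Step 15
Reactants: 27 4-(benzyloxy)benzaldehyde; 28 methyl propiolate
Product: 30 methyl (4S)-4-[4-(benzyloxy)phenyl]-4-hydroxybut-2-ynoate, via alkynyl(methyl)zinc 29 (not isolated)
Conditions: (R,R)-ProPhenol (10 mol %), Ph3P=O (20 mol %), Me2Zn, PhMe, 4 °C; aq. NH4Cl
Reagents that add atoms: none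
Why: Zinc–ProPhenol catalysed asymmetric alkynylation, in which the dinuclear zinc complex binds the aldehyde and alkynylzinc 29 and delivers the alkynyl group to one face of the aldehyde, which sets the carbinol centre as S.

Step 16
Reactants: 30 methyl (4S)-4-[4-(benzyloxy)phenyl]-4-hydroxybut-2-ynoate
Product: 32 (5R)-5-[4-(benzyloxy)phenyl]furan-2(5H)-one, via Z-hydroxy enoate 31 (not isolated)
Conditions: H2 (1 atm), Pd/CaCO3 poisoned with Pb(OAc)2, quinoline, EtOAc, rt; then PPTS (cat.), CH2Cl2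
Reagents that add atoms: none
Why: Lindlar semi-hydrogenation gives the Z alkene, whose hydroxyl and ester then lactonise by transesterification, the carbinol centre being untouched (it becomes C5 and is R by change of priorities only).

Step 17
Reactants: 32 (5R)-5-[4-(benzyloxy)phenyl]furan-2(5H)-one; 33 1,3-bis(benzyloxy)-5-bromobenzene
Product: 35 (4S,5R)-4-[3,5-bis(benzyloxy)phenyl]-5-[4-(benzyloxy)phenyl]oxolan-2-one, via arylmagnesium bromide 34 (not isolated)
Conditions: 33, Mg, THF; CuBr·SMe2 (20 mol %), THF, −78 °C, then 32; aq. NH4Cl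
Reagents that add atoms: none
Why: Copper-catalysed conjugate addition of the aryl Grignard reagent, the arylcopper adding to C4 on the face opposite the C5 aryl group, which sets C4 as S, trans to C5.

Step 18
Reactants: 35 (4S,5R)-4-[3,5-bis(benzyloxy)phenyl]-5-[4-(benzyloxy)phenyl]oxolan-2-one; 36 1-(benzyloxy)-4-bromobenzene
Product: 39 (4S,5R)-4-[3,5-bis(benzyloxy)phenyl]-2,5-bis[4-(benzyloxy)phenyl]-4,5-dihydrofuran, via aryllithium 37 (not isolated), via hemiketal 38 (not isolated)
Conditions: 36, n-BuLi, THF, −78 °C; then 35, −78 °C; aq. NH4Cl; then PPTS (cat.), PhMe, 4 Å MS, 80 °C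
Reagents that add atoms: none
Why: Addition of the aryllithium to the lactone carbonyl stops at the lithium lactolate at −78 °C, and acid-catalysed dehydration of hemiketal 38 gives the aryl-conjugated cyclic enol ether with C4 and C5 untouched.

Step 19
Reactants: 39 (4S,5R)-4-[3,5-bis(benzyloxy)phenyl]-2,5-bis[4-(benzyloxy)phenyl]-4,5-dihydrofuran
Product: 40 (4S,5R)-4-[3,5-bis(benzyloxy)phenyl]-2,5-bis[4-(benzyloxy)phenyl]-3-bromo-4,5-dihydrofuran
Conditions: NBS, 2,6-lutidine, CH2Cl2, −78 to 0 °C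
Reagents that add atoms: N-bromosuccinimide O=C1CCC(=O)N1Br
Why: Electrophilic bromination of the enol ether at its β-carbon (C3) and loss of the C3 proton from the aryl-stabilised oxocarbenium ion give the vinyl bromide, the enol ether reacting far faster at −78 °C than the alkoxyarene rings.

Step 20
Reactants: 40 bromo-dihydrofuran; 26 benzylated aryl bromide
Product: 43 (2S,3S)-2-[4-(benzyloxy)phenyl]-6-{[4-(benzyloxy)benzyl]oxy}-3-[3,5-bis(benzyloxy)phenyl]-4-{(4R,5R)-4-[3,5-bis(benzyloxy)phenyl]-2,5-bis[4-(benzyloxy)phenyl]-4,5-dihydrofuran-3-yl}-2,3-dihydro-1-benzofuran, via vinyllithium 41 (not isolated), via vinylzinc chloride 42 (not isolated)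
Conditions: 40, t-BuLi (2 equiv), THF, −78 °C; ZnCl2; then 26, Pd2(dba)3 (2.5 mol %), RuPhos (10 mol %), THF, 65 °C
Reagents that add atoms: none
Why: Negishi coupling, in which bromine–lithium exchange and transmetalation give vinylzinc 42 and a zerovalent palladium catalyst carrying the bulky biaryl phosphine joins its C3 to C4 of aryl bromide 26, a ligand class known to couple ortho-hindered partners, with no stereocentre formed.

Step 21
Reactants: 43 tetrasubstituted enol ether
Product: 44 (2S,3S)-2-[4-(benzyloxy)phenyl]-6-{[4-(benzyloxy)benzyl]oxy}-3-[3,5-bis(benzyloxy)phenyl]-4-{(2R,3R,4S,5R)-4-[3,5-bis(benzyloxy)phenyl]-2,5-bis[4-(benzyloxy)phenyl]oxolan-3-yl}-2,3-dihydro-1-benzofuran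
Conditions: H2 (30 bar), 5% Pt/C, EtOAc, rt
Reagents that add atoms: none
Why: Heterogeneous syn hydrogenation should deliver both hydrogens to C2 and C3 of the dihydrofuran from the face opposite the allylic C4 aryl group, so that the C2 and C3 aryl groups end up cis to each other and to the C4 aryl group (C2 R, C3 R) while the C5 aryl group stays trans, platinum being chosen because it reduces alkenes without cleaving benzylic C–O bonds.

Step 22
Reactants: 44 fully benzylated oxolane
Product: 45 5-[(2S,3S)-4-[(2R,3R,4S,5R)-4-(3,5-dihydroxyphenyl)-2,5-bis(4-hydroxyphenyl)oxolan-3-yl]-6-hydroxy-2-(4-hydroxyphenyl)-2,3-dihydro-1-benzofuran-3-yl]benzene-1,3-diol (target)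
Conditions: H2 (1 atm), 10% Pd/C, THF–MeOH, rt
Reagents that add atoms: none
Why: Hydrogenolysis on palladium cleaves the nine primary benzylic O–CH2 bonds much faster than the secondary benzylic ring C–O bonds and touches no stereocentre, which avoids the Lewis acids that would ionise the oxolane C2–O bond.

**Compound list**

1 | 1-bromo-3,5-dimethoxybenzene | COc1cc(Br)cc(OC)c1 | starting material
2 | N-[(2-bromo-4,6-dimethoxyphenyl)methylidene]-N-methylmethanaminium chloride | C[N+](C)=Cc1c(Br)cc(OC)cc1OC.[Cl-] | intermediate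
3 | 2-bromo-4,6-dimethoxybenzaldehyde | COc1cc(Br)c(C=O)c(OC)c1 | intermediate
4 | 2-bromo-4,6-dihydroxybenzaldehyde | Oc1cc(Br)c(C=O)c(O)c1 | intermediate
5 | 4-(benzyloxy)benzyl chloride | ClCc1ccc(OCc2ccccc2)cc1 | starting material
6 | 2-bromo-4,6-bis{[4-(benzyloxy)benzyl]oxy}benzaldehyde | O=Cc1c(Br)cc(OCc2ccc(OCc3ccccc3)cc2)cc1OCc1ccc(OCc2ccccc2)cc1 | intermediate
7 | N-[2-Ar-1-(4-methylbenzenesulfonyl)ethenyl]formamide | O=CNC(=Cc1c(Br)cc(OCc2ccc(OCc3ccccc3)cc2)cc1OCc1ccc(OCc2ccccc2)cc1)S(=O)(=O)c1ccc(C)cc1 | intermediate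
8 | 2-Ar-acetonitrile | N#CCc1c(Br)cc(OCc2ccc(OCc3ccccc3)cc2)cc1OCc1ccc(OCc2ccccc2)cc1 | intermediate
9 | 2-Ar-acetic acid | OC(=O)Cc1c(Br)cc(OCc2ccc(OCc3ccccc3)cc2)cc1OCc1ccc(OCc2ccccc2)cc1 | intermediate
10 | methyl 2-Ar-acetate | COC(=O)Cc1c(Br)cc(OCc2ccc(OCc3ccccc3)cc2)cc1OCc1ccc(OCc2ccccc2)cc1 | intermediate
11 | methyl 2-Ar-2-diazoacetate | COC(=O)C(=[N+]=[N-])c1c(Br)cc(OCc2ccc(OCc3ccccc3)cc2)cc1OCc1ccc(OCc2ccccc2)cc1 | intermediate
12 | methyl (2S,3R)-2-[4-(benzyloxy)phenyl]-6-{[4-(benzyloxy)benzyl]oxy}-4-bromo-2,3-dihydro-1-benzofuran-3-carboxylate (cis) | c1ccccc1COc1ccc([C@H]2Oc3cc(OCc4ccc(OCc5ccccc5)cc4)cc(Br)c3[C@H]2C(=O)OC)cc1 | intermediate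
13 | methyl (2S,3S)-2-[4-(benzyloxy)phenyl]-6-{[4-(benzyloxy)benzyl]oxy}-4-bromo-2,3-dihydro-1-benzofuran-3-carboxylate (trans; Q-CO2Me) | c1ccccc1COc1ccc([C@H]2Oc3cc(OCc4ccc(OCc5ccccc5)cc4)cc(Br)c3[C@@H]2C(=O)OC)cc1 | intermediate
14 | (2S,3S)-2-[4-(benzyloxy)phenyl]-6-{[4-(benzyloxy)benzyl]oxy}-4-bromo-2,3-dihydro-1-benzofuran-3-carboxylic acid (Q-CO2H) | c1ccccc1COc1ccc([C@H]2Oc3cc(OCc4ccc(OCc5ccccc5)cc4)cc(Br)c3[C@@H]2C(=O)O)cc1 | intermediate
15 | 2,2,6-trimethyl-4H-1,3-dioxin-4-one | CC1=CC(=O)OC(C)(C)O1 | starting material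
16 | lithium 2,2-dimethyl-6-methylidene-6H-1,3-dioxin-4-olate | [Li]OC1=CC(=C)OC(C)(C)O1 | intermediate
17 | 2,2-dimethyl-6-(2-oxopropyl)-4H-1,3-dioxin-4-one | CC(=O)CC1=CC(=O)OC(C)(C)O1 | intermediate
18 | 1-(Q-carbonyl)-1H-imidazole | c1ccccc1COc1ccc([C@H]2Oc3cc(OCc4ccc(OCc5ccccc5)cc4)cc(Br)c3[C@@H]2C(=O)n2ccnc2)cc1 | intermediate
19 | dilithium dianion of 17 (deprotonated at CH3 and at the ring-bound CH2) | [Li+].[Li+].[CH2-]C(=O)[CH-]C1=CC(=O)OC(C)(C)O1 | intermediate
20 | 6-(4-Q-2,4-dioxobutyl)-2,2-dimethyl-4H-1,3-dioxin-4-one | c1ccccc1COc1ccc([C@H]2Oc3cc(OCc4ccc(OCc5ccccc5)cc4)cc(Br)c3[C@@H]2C(=O)CC(=O)CC2=CC(=O)OC(C)(C)O2)cc1 | intermediate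
21 | 7-Q-3,5,7-trioxohept-1-en-1-one (acylketene) | c1ccccc1COc1ccc([C@H]2Oc3cc(OCc4ccc(OCc5ccccc5)cc4)cc(Br)c3[C@@H]2C(=O)CC(=O)CC(=O)C=C=O)cc1 | intermediate
22 | methyl 7-Q-3,5,7-trioxoheptanoate | c1ccccc1COc1ccc([C@H]2Oc3cc(OCc4ccc(OCc5ccccc5)cc4)cc(Br)c3[C@@H]2C(=O)CC(=O)CC(=O)CC(=O)OC)cc1 | intermediate
23 | methyl 2-Q-4,6-dihydroxybenzoate | c1ccccc1COc1ccc([C@H]2Oc3cc(OCc4ccc(OCc5ccccc5)cc4)cc(Br)c3[C@@H]2c2cc(O)cc(O)c2C(=O)OC)cc1 | intermediate
24 | 2-Q-4,6-dihydroxybenzoic acid | c1ccccc1COc1ccc([C@H]2Oc3cc(OCc4ccc(OCc5ccccc5)cc4)cc(Br)c3[C@@H]2c2cc(O)cc(O)c2C(=O)O)cc1 | intermediate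
25 | 5-Q-benzene-1,3-diol | c1ccccc1COc1ccc([C@H]2Oc3cc(OCc4ccc(OCc5ccccc5)cc4)cc(Br)c3[C@@H]2c2cc(O)cc(O)c2)cc1 | intermediate
26 | (2S,3S)-2-[4-(benzyloxy)phenyl]-6-{[4-(benzyloxy)benzyl]oxy}-3-[3,5-bis(benzyloxy)phenyl]-4-bromo-2,3-dihydro-1-benzofuran | c1ccccc1COc1ccc([C@H]2Oc3cc(OCc4ccc(OCc5ccccc5)cc4)cc(Br)c3[C@@H]2c2cc(OCc3ccccc3)cc(OCc3ccccc3)c2)cc1 | intermediate
27 | 4-(benzyloxy)benzaldehyde | O=Cc1ccc(OCc2ccccc2)cc1 | starting material
28 | methyl propiolate | C#CC(=O)OC | starting material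
29 | (3-methoxy-3-oxoprop-1-yn-1-yl)(methyl)zinc | C[Zn]C#CC(=O)OC | intermediate
30 | methyl (4S)-4-[4-(benzyloxy)phenyl]-4-hydroxybut-2-ynoate | COC(=O)C#C[C@@H](O)c1ccc(OCc2ccccc2)cc1 | intermediate
31 | methyl (2Z,4R)-4-[4-(benzyloxy)phenyl]-4-hydroxybut-2-enoate | COC(=O)/C=C\[C@@H](O)c1ccc(OCc2ccccc2)cc1 | intermediate
32 | (5R)-5-[4-(benzyloxy)phenyl]furan-2(5H)-one | O=C1C=C[C@H](c2ccc(OCc3ccccc3)cc2)O1 | intermediate
33 | 1,3-bis(benzyloxy)-5-bromobenzene | Brc1cc(OCc2ccccc2)cc(OCc2ccccc2)c1 | starting material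
34 | [3,5-bis(benzyloxy)phenyl]magnesium bromide | Br[Mg]c1cc(OCc2ccccc2)cc(OCc2ccccc2)c1 | intermediate
35 | (4S,5R)-4-[3,5-bis(benzyloxy)phenyl]-5-[4-(benzyloxy)phenyl]oxolan-2-one (trans) | O=C1C[C@@H](c2cc(OCc3ccccc3)cc(OCc3ccccc3)c2)[C@H](c2ccc(OCc3ccccc3)cc2)O1 | intermediate
36 | 1-(benzyloxy)-4-bromobenzene | Brc1ccc(OCc2ccccc2)cc1 | starting material
37 | [4-(benzyloxy)phenyl]lithium | [Li]c1ccc(OCc2ccccc2)cc1 | intermediate
38 | (4S,5R)-4-[3,5-bis(benzyloxy)phenyl]-2,5-bis[4-(benzyloxy)phenyl]oxolan-2-ol (both C2 anomers) | OC1(c2ccc(OCc3ccccc3)cc2)C[C@@H](c2cc(OCc3ccccc3)cc(OCc3ccccc3)c2)[C@H](c2ccc(OCc3ccccc3)cc2)O1 | intermediate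
39 | (4S,5R)-4-[3,5-bis(benzyloxy)phenyl]-2,5-bis[4-(benzyloxy)phenyl]-4,5-dihydrofuran | C1=C(c2ccc(OCc3ccccc3)cc2)O[C@@H](c2ccc(OCc3ccccc3)cc2)[C@@H]1c1cc(OCc2ccccc2)cc(OCc2ccccc2)c1 | intermediate
40 | (4S,5R)-4-[3,5-bis(benzyloxy)phenyl]-2,5-bis[4-(benzyloxy)phenyl]-3-bromo-4,5-dihydrofuran | BrC1=C(c2ccc(OCc3ccccc3)cc2)O[C@@H](c2ccc(OCc3ccccc3)cc2)[C@@H]1c1cc(OCc2ccccc2)cc(OCc2ccccc2)c1 | intermediate
41 | {(4S,5R)-4-[3,5-bis(benzyloxy)phenyl]-2,5-bis[4-(benzyloxy)phenyl]-4,5-dihydrofuran-3-yl}lithium | [Li]C1=C(c2ccc(OCc3ccccc3)cc2)O[C@@H](c2ccc(OCc3ccccc3)cc2)[C@@H]1c1cc(OCc2ccccc2)cc(OCc2ccccc2)c1 | intermediate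
42 | {(4S,5R)-4-[3,5-bis(benzyloxy)phenyl]-2,5-bis[4-(benzyloxy)phenyl]-4,5-dihydrofuran-3-yl}zinc chloride | Cl[Zn]C1=C(c2ccc(OCc3ccccc3)cc2)O[C@@H](c2ccc(OCc3ccccc3)cc2)[C@@H]1c1cc(OCc2ccccc2)cc(OCc2ccccc2)c1 | intermediate
43 | (2S,3S)-2-[4-(benzyloxy)phenyl]-6-{[4-(benzyloxy)benzyl]oxy}-3-[3,5-bis(benzyloxy)phenyl]-4-{(4R,5R)-4-[3,5-bis(benzyloxy)phenyl]-2,5-bis[4-(benzyloxy)phenyl]-4,5-dihydrofuran-3-yl}-2,3-dihydro-1-benzofuran | c1ccccc1COc1ccc([C@H]2Oc3cc(OCc4ccc(OCc5ccccc5)cc4)cc(C4=C(c5ccc(OCc6ccccc6)cc5)O[C@@H](c5ccc(OCc6ccccc6)cc5)[C@@H]4c4cc(OCc5ccccc5)cc(OCc5ccccc5)c4)c3[C@@H]2c2cc(OCc3ccccc3)cc(OCc3ccccc3)c2)cc1 | intermediate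
44 | (2S,3S)-2-[4-(benzyloxy)phenyl]-6-{[4-(benzyloxy)benzyl]oxy}-3-[3,5-bis(benzyloxy)phenyl]-4-{(2R,3R,4S,5R)-4-[3,5-bis(benzyloxy)phenyl]-2,5-bis[4-(benzyloxy)phenyl]oxolan-3-yl}-2,3-dihydro-1-benzofuran | c1ccccc1COc1ccc([C@H]2Oc3cc(OCc4ccc(OCc5ccccc5)cc4)cc([C@H]4[C@@H](c5cc(OCc6ccccc6)cc(OCc6ccccc6)c5)[C@H](c5ccc(OCc6ccccc6)cc5)O[C@H]4c4ccc(OCc5ccccc5)cc4)c3[C@@H]2c2cc(OCc3ccccc3)cc(OCc3ccccc3)c2)cc1 | intermediate
45 | 5-[(2S,3S)-4-[(2R,3R,4S,5R)-4-(3,5-dihydroxyphenyl)-2,5-bis(4-hydroxyphenyl)oxolan-3-yl]-6-hydroxy-2-(4-hydroxyphenyl)-2,3-dihydro-1-benzofuran-3-yl]benzene-1,3-diol | Oc1ccc([C@H]2Oc3cc(O)cc([C@H]4[C@@H](c5cc(O)cc(O)c5)[C@H](c5ccc(O)cc5)O[C@H]4c4ccc(O)cc4)c3[C@@H]2c2cc(O)cc(O)c2)cc1 | target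

**Step count and risk**

Total: 22 steps. Longest linear sequence: 16 steps (1 to 9, 11 to 14, 20 to 22).

Most likely to fail, step 12 (key step). The triketo ester may fold by Claisen acylation instead of aldol addition onto the hindered, α-branched ketone; the acylketene may be captured by the chain enol before methanol reaches it; or carbonate may ionise C3 and open the dihydrofuran by loss of the aryloxide. The fallback sets out from 20 and uses neither ketene nor ester, so that neither Claisen closure nor pyranone formation is possible. Et3N in CH2Cl2 at room temperature should make the ring carbon C5 of the intact dioxinone add to the C3-bound ketone, and aromatisation gives the acetonide-protected resorcylate 5-Q-7-hydroxy-2,2-dimethyl-4H-1,3-benzodioxin-4-one F1. KOH in aqueous methanol at 90 °C then opens the acetonide, the liberated acid 24 decarboxylates, and the route is rejoined at 25.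

Step 20. Both partners are crowded (a tetrasubstituted vinylzinc and an ortho-branched aryl bromide), so slow transmetalation, protonation of the vinylzinc and homocoupling may take over. The fallback sets out from 35 and 26 and forms the same bond by enolate arylation. Me(MeO)NH·HCl with i-PrMgCl opens the lactone to the hydroxy Weinreb amide F2, and t-BuMe2SiOTf with 2,6-lutidine gives the silyl ether F3. 4-(Benzyloxy)phenylmagnesium bromide then gives the aryl ketone F4. Palladium-catalysed ketone α-arylation with 26 (Pd(OAc)2, XPhos, NaOt-Bu, PhMe, 80 °C) gives the α-arylated ketone F5 as either C2 epimer, which does not matter because that carbon becomes sp2. Bu4NF followed by PPTS in warm toluene removes the silyl group and closes and dehydrates the hemiketal, and the route is rejoined at 43.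

Step 21. Hydrogen may be delivered with poor facial selectivity (syn to the C4 aryl group, which would give the C2 and C3 epimers), the crowded tetrasubstituted alkene may not be reduced at all, or ring benzylic C–O bonds may be hydrogenolysed under forcing conditions. The fallback sets out from 43 and is an ionic hydrogenation (Et3SiH in excess, CF3CO2H, CH2Cl2, −78 to −40 °C). Protonation at dihydrofuran C3 from the face away from the C4 aryl group and hydride transfer to the oxocarbenium carbon C2 anti to the new C3 aryl group should set the same two centres stepwise; the cation has to be trapped cold, before it equilibrates through the enol ether to the C3 epimer. It comes back at 44 and makes no further compound (none F0).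

**Further compounds**

F1 | step 12 | 5-Q-7-hydroxy-2,2-dimethyl-4H-1,3-benzodioxin-4-one | c1ccccc1COc1ccc([C@H]2Oc3cc(OCc4ccc(OCc5ccccc5)cc4)cc(Br)c3[C@@H]2c2cc(O)cc3OC(C)(C)OC(=O)c23)cc1
F2 | step 20 | (3S,4R)-3-[3,5-bis(benzyloxy)phenyl]-4-[4-(benzyloxy)phenyl]-4-hydroxy-N-methoxy-N-methylbutanamide | CON(C)C(=O)C[C@@H](c1cc(OCc2ccccc2)cc(OCc2ccccc2)c1)[C@@H](O)c1ccc(OCc2ccccc2)cc1
F3 | step 20 | (3S,4R)-3-[3,5-bis(benzyloxy)phenyl]-4-[4-(benzyloxy)phenyl]-4-[(tert-butyldimethylsilyl)oxy]-N-methoxy-N-methylbutanamide | CON(C)C(=O)C[C@@H](c1cc(OCc2ccccc2)cc(OCc2ccccc2)c1)[C@@H](O[Si](C)(C)C(C)(C)C)c1ccc(OCc2ccccc2)cc1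
F4 | step 20 | (3S,4R)-3-[3,5-bis(benzyloxy)phenyl]-1,4-bis[4-(benzyloxy)phenyl]-4-[(tert-butyldimethylsilyl)oxy]butan-1-one | O=C(C[C@@H](c1cc(OCc2ccccc2)cc(OCc2ccccc2)c1)[C@@H](O[Si](C)(C)C(C)(C)C)c1ccc(OCc2ccccc2)cc1)c1ccc(OCc2ccccc2)cc1
F5 | step 20 | (3S,4R)-2-{(2S,3S)-2-[4-(benzyloxy)phenyl]-6-{[4-(benzyloxy)benzyl]oxy}-3-[3,5-bis(benzyloxy)phenyl]-2,3-dihydro-1-benzofuran-4-yl}-3-[3,5-bis(benzyloxy)phenyl]-1,4-bis[4-(benzyloxy)phenyl]-4-[(tert-butyldimethylsilyl)oxy]butan-1-one (either C2 epimer) | c1ccccc1COc1ccc([C@H]2Oc3cc(OCc4ccc(OCc5ccccc5)cc4)cc(C(C(=O)c4ccc(OCc5ccccc5)cc4)[C@@H](c4cc(OCc5ccccc5)cc(OCc5ccccc5)c4)[C@@H](O[Si](C)(C)C(C)(C)C)c4ccc(OCc5ccccc5)cc4)c3[C@@H]2c2cc(OCc3ccccc3)cc(OCc3ccccc3)c2)cc1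
F0 | step 21 | none | none
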